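Waiting cannot bring the free monomer of this flask to zero: each living end hands monomer back at 0.074 min⁻¹, while it takes monomer up at 1.8 L mol⁻¹ min⁻¹ times the free monomer.

free monomer 0.10 M; initiator 0.5 mol%; time 10 d

    free monomer + initiator → living end + monomer in chains (k1 = 0.022 L mol⁻¹ min⁻¹)
    2 initiator → spent initiator (k2 = 0.77 L mol⁻¹ min⁻¹)
    monomer in chains + living end → free monomer + living end, rate k3*[living end] as long as [monomer in chains] is above zero (k3 = 0.074 min⁻¹)
    free monomer + living end → monomer in chains + living end, rate k4*[living end]*[free monomer] (k4 = 1.8 L mol⁻¹ min⁻¹)

- for a step with 2 of a species take k times the square, and two of it per event
- the average divides the monomer in chains by the number of chains begun, living and dead together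
- run time (flask): 10 d

1. average number of monomer units in a chain (chains begun, living or dead) at 10 d
2. part of the free monomer that has reacted at 10 d

Taking up and giving back cancel at 0.0411 M, the give-back constant over the take-up constant. Call this level of free monomer the floor; the field says equilibrium monomer concentration.

The first way has no clock. You assume the flask has come to rest on the floor:

part reacted = (charge − floor) / charge = 58.9%

The second way has a clock, so it needs the chains. Initiator is charged at 5.00 × 10⁻⁴ M. With free monomer held at its charge, starting chains and pairing share it out through a scale s = 0.00143 M:

chains = s × ln(1 + initiator charge / s) = 4.29 × 10⁻⁴ M

Take those chains as present from the start. The gap to the floor, 0.0589 M, then falls by a power of ten every 2.07 d. That is shorter than the run, so 10 d holds 4.83 powers of ten: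

gap left = 8.79 × 10⁻⁷ M, part reacted = 58.9%

The two ways agree, but both lean on the floor, so the agreement is no test of the floor; it says that, on my count of chains, the run is long enough to reach it. Dividing the monomer above the floor by the chains, I commit to 137 units per chain.

The forecast gave 139 units and 58.9%, holding that “the propagation and depropagation steps have long since balanced”.

The flask gives 138 units per chain and 58.9% reacted at 10 d, with free monomer at 41.1% of its charge, where the floor over the charge is 41.1%.

Now take the neighbouring flask charged with 0.025 M of free monomer at the same loading, which is less than the floor. The same subtraction over its charge gives −64.4%, a negative part reacted. At 10 d that neighbouring flask still holds 99.9% of its charge as free monomer, with 0.0620% reacted, and its chains average 0.145 monomer units.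

The numbers are those of an exercise; what happens was integrated by code.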